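(Readings and results are simulated for substances that don't exist; the scatter is artificial.)

| flask | left-handed substrate | right-handed substrate | partner | precatalyst | remark | time |
|---|---|---|---|---|---|---|
| Tuesday's | 0.50 M | 0.50 M | 0.30 M | 33 mM | the very flask that is asked about, followed so far |  |
| Friday's | 0.34 M | 0.34 M | 0.30 M | 33 mM | run made earlier |  |
| flask | 0.50 M | 0.50 M | 0.300 M | 33 mM |  | 3.0 d |

| run | time / h | left-handed product / % | right-handed substrate / % |
|---|---|---|---|
| Tuesday's | 2.00 | 1.0 | 49.7 |
| Tuesday's | 4.00 | 3.7 | 48.8 |
| Tuesday's | 6.00 | 5.6 | 47.4 |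
| Tuesday's | 8.00 | 8.1 | 47.5 |
| Tuesday's | 10.0 | 10.5 | 45.9 |
| Tuesday's | 12.0 | 11.9 | 45.6 |
| Tuesday's | 15.0 | 14.1 | 44.8 |
| Friday's | 2.50 | 1.5 | 49.6 |
| Friday's | 4.00 | 3.5 | 48.6 |
| Friday's | 5.00 | 4.5 | 48.4 |
| Friday's | 8.00 | 8.8 | 46.5 |
| Friday's | 12.0 | 13.7 | 43.3 |
| Friday's | 20.0 | 19.9 | 41.9 |
| Friday's | 30.0 | 23.4 | 39.6 |

(scatter of a reading: 0.3 percentage points)

- catalyst is single-handed; left-handed substrate and right-handed substrate are mirror images of each other, charged as a racemate, each of them at the stated concentration

- concentration of left-handed product at 3.0 d, in M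
- concentration of right-handed substrate at 3.0 d, in M
- concentration of right-handed product at 3.0 d, in M

**Two rates.** In a one-step world you follow one rate. This flask has two: left-handed and right-handed substrate compete for one partner, and you want the ratio of their rates.

**Selectivity factor.** At equal amounts, left-handed product forms s times as fast as right-handed product. Take the log of charge over what is left, for each substrate, and divide left-handed by right-handed. Friday's last reading gives a selectivity factor of 2.71.

**The drift.** Partner at 0.300 M is less than the substrates' 1.00 M, so I treat it as the limiting reagent, one per product. The products read in Tuesday's flask at 15.0 h equal 64.3 % of its partner charge, and you wait 3.0 d, so as an estimate I count the charge as product. Split at s, that is 0.219 M left-handed and 0.0809 M right-handed. Left-handed substrate then stands lower, so the ratio ends near 1.81. The mean, 2.26, gives me 0.208 M and 0.0920 M.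

**The forecast.** It says “Partner is limiting” and gives 0.207 M left-handed product, 0.412 M right-handed substrate and 0.088 M right-handed product. My right-handed product is higher.

**The result.** The flask gives 0.196 M, 0.416 M and 0.0840 M, so the forecast is right within its margins.

    partner + catalyst + left-handed substrate → catalyst + left-handed product (k = 17.0 L² mol⁻² h⁻¹)
    partner + catalyst + right-handed substrate → catalyst + right-handed product (k = 6.30 L² mol⁻² h⁻¹)
    catalyst ⇌ dormant form (K = 0.640, k = 0.160 h⁻¹)
    partner + precatalyst → catalyst + spent reagent (k = 0.260 L mol⁻¹ h⁻¹)

**Same reckoning.** This flask's product ratio is 2.33, beside my mean of 2.26. The two products hold 0.280 M of this flask's 0.300 M partner charge, not the whole charge I counted, and spent reagent stands at 0.0202 M. In the neighbouring flask with 0.12 M partner, the split at s is 0.0876 M and 0.0324 M, and the mean ratio is 2.55. That neighbouring flask holds 0.0764 M left-handed and 0.0298 M right-handed product, a ratio of 2.56.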